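**Plan** (cembrane numbering: C1 ring-junction CH, C3 lactone O–CH, C4 carbinol, C7, C8=C19, C11/C12, C15/C16 lactone α-carbon and carbonyl)
- Cuts: C7–OOH back to a (7R)-alcohol (one SN2 inversion), the 11,12-epoxide back to the E alkene, C8=C19 back to a C8 ketone; then the ring bond C9–C10, with CO2 put back between C9 and the oxygen on C10, so that the 14-membered carbocycle becomes a 16-membered allyl β-keto lactone; this is opened at its ester C–O bond and the chain is cut at C4–C5 and C11=C12.
- Enabling feature: C9 is the α-carbon of the latent C8 ketone and C10 is the allylic terminus of the C11=C12 alkene that precedes the epoxide, so C9–C10 is exactly the bond an allyl β-keto ester forms when it loses CO2.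
- Forward order: δ-lactone (oxidative lactonisation), chain joined at C4–C5, 16-membered β-keto lactone (acylketene trapping), 14-membered carbocycle (ring contraction with loss of CO2), epoxide last.
- Stereochemistry: C1 from (R)-limonene; C3 and C15 by base equilibration to the all-equatorial lactone; C4 by Felkin–Anh addition next to C3; C7 from (R)-malic acid, inverted once at the end; C11/C12 by Shi epoxidation.

Key step: step 20

Remark: C7 is carried as the (R)-configured p-methoxybenzyl (PMB) ether from commercially available (R)-malic acid so that a single SN2 displacement gives the (7S)-hydroperoxide, and the tertiary C4–OH is silylated (step 22) before C7 is activated so that it cannot close a tetrahydrofuran onto C7.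

Step 1
Reactants: 1 (R)-malic acid
Product: 2 (R)-butane-1,2,4-triol
Conditions: BH3·SMe2, B(OMe)3, THF, 0 °C to rt; MeOH
Reagents that add atoms: none
Why: Borane reduction of both carboxyl groups leaves the carbinol centre untouched, so the triol keeps the R configuration that becomes C7.

Step 2
Reactants: 2 (R)-butane-1,2,4-triol
Product: 3 cis p-methoxybenzylidene acetal
Conditions: 4-MeOC6H4CH(OMe)2, CSA (cat.), CH2Cl2, rt
Reagents that add atoms: 4-methoxybenzaldehyde dimethyl acetal (COc1ccc(cc1)C(OC)OC)
Why: Transacetalisation under thermodynamic control should favour the six-membered 1,3-dioxane across the secondary and the remote primary hydroxyl with the aryl group equatorial (acetal carbon cis to the hydroxymethyl group), which leaves the C8 hydroxyl free.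

Step 3
Reactants: 3 cis p-methoxybenzylidene acetal
Product: 4 triethylsilyl ether of the acetal
Conditions: Et3SiCl, imidazole, CH2Cl2, 0 °C
Reagents that add atoms: chlorotriethylsilane (CC[Si](Cl)(CC)CC)
Why: Standard silylation of the primary alcohol; a primary triethylsilyl ether is chosen because Swern conditions can later oxidise it directly to the aldehyde.

Step 4
Reactants: 4 triethylsilyl ether of the acetal
Product: 5 PMB ether alcohol
Conditions: iBu2AlH, CH2Cl2, −78 to 0 °C
Reagents that add atoms: none
Why: Reductive acetal opening, in which iBu2AlH coordinates the less hindered primary acetal oxygen and cleaves its C–O bond, should leave the PMB group on the secondary (C7) oxygen and free the primary C5 hydroxyl.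

Step 5
Reactants: 5 PMB ether alcohol
Product: 6 iodide
Conditions: I2, PPh3, imidazole, CH2Cl2, 0 °C
Reagents that add atoms: iodine (II)
Why: Appel-type iodination of the primary alcohol under buffered conditions that spare the silyl ether and do not involve the stereocentre.

Step 6
Reactants: 7 (R)-limonene
Product: 8 p-menth-1-en-9-ol
Conditions: 9-BBN, THF, 0 °C to rt; NaOH, H2O2
Reagents that add atoms: hydrogen peroxide (OO)
Why: Hydroboration–oxidation with bulky 9-BBN is selective for the 1,1-disubstituted isopropenyl alkene and gives the primary alcohol; the new centre (C15) is not controlled here and is corrected in step 14.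

Step 7
Reactants: 8 p-menth-1-en-9-ol
Product: 11 keto acetal, via hydroperoxy lactol 9 (not isolated), via hydroperoxy acetal 10 (not isolated)
Conditions: O3, CH2Cl2/MeOH, −78 °C; TsOH·H2O, rt; NaHCO3, then Me2S
Reagents that add atoms: ozone ([O-][O+]=O); methanol (CO)
Why: Ozonolysis in methanol with in-flask acetalisation and reductive work-up: the carbonyl oxide forms at the more substituted carbon and is trapped as a methoxy hydroperoxide (reduced to the C12 methyl ketone), while the C3 aldehyde is captured by the side-chain hydroxyl and methanol as a cyclic mixed acetal, C1 being untouched.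

Step 8
Reactants: 11 keto acetal; 12 triethyl phosphonoacetate
Product: 13 E enoate
Conditions: NaH, THF, 0 to 50 °C
Reagents that add atoms: none
Why: Horner–Wadsworth–Emmons olefination of the methyl ketone should give mainly the E trisubstituted enoate (ester trans to the longer chain), the minor Z isomer being removed by chromatography.

Step 9
Reactants: 13 E enoate
Product: 14 allylic alcohol
Conditions: iBu2AlH, CH2Cl2, −78 °C
Reagents that add atoms: none
Why: 1,2-Reduction of the unsaturated ester gives the C10 allylic alcohol without touching the acetal or the alkene geometry.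

Step 10
Reactants: 14 allylic alcohol
Product: 15 silyl ether
Conditions: tBuPh2SiCl, imidazole, DMF, rt
Reagents that add atoms: tert-butyl(chloro)diphenylsilane (CC(C)(C)[Si](Cl)(c1ccccc1)c1ccccc1)
Why: Silylation of the primary allylic alcohol with an acid-stable group that survives acetal hydrolysis and the oxidations until fluoride removes it before macrolactonisation.

Step 11
Reactants: 15 silyl ether
Product: 16 lactol
Conditions: 1 M HCl, THF, rt
Reagents that add atoms: water (O)
Why: Acid hydrolysis of the 2-methoxytetrahydropyran releases the lactol (masked C3 aldehyde) while the tert-butyldiphenylsilyl ether is stable.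

Step 12
Reactants: 16 lactol; 17 ethyl vinyl ether
Product: 20 keto diol, via 1-ethoxyvinyllithium 18 (not isolated), via enol ether diol 19 (not isolated)
Conditions: 17, tBuLi, THF, −78 to 0 °C; then 16, −78 to 0 °C; then 0.5 M HCl, 0 °C
Reagents that add atoms: water (O)
Why: 1-Ethoxyvinyllithium, an acetyl anion equivalent, adds to the open hydroxy aldehyde form of the lactol and mild acid hydrolysis of the enol ether gives the α-hydroxy methyl ketone; C3 forms as a mixture and is set in step 14.

Step 13
Reactants: 20 keto diol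
Product: 22 acetyl lactone mixture, via hydroxy lactol 21 (not isolated)
Conditions: TEMPO (cat.), PhI(OAc)2, CH2Cl2, rt
Reagents that add atoms: none
Why: Oxidative lactonisation of a 1,5-diol: the primary alcohol is oxidised selectively to the aldehyde, which the C3 hydroxyl traps as a six-membered lactol that is oxidised on to the δ-lactone.

Step 14
Reactants: 22 acetyl lactone mixture
Product: 23 acetyl lactone
Conditions: DBU, toluene, 80 °C
Reagents that add atoms: none
Why: Amine-base epimerisation through the enolates: C3–H (α to the ketone) and C15–H (α to the lactone carbonyl) are the only exchangeable centres, and equilibration should favour the lactone with acetyl, side chain and methyl all equatorial (C3 cis and C15 trans to the fixed C1), any remaining C15 epimer being separated and resubmitted.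

Step 15
Reactants: 23 acetyl lactone; 6 iodide
Product: 26 tertiary alcohol, via alkyllithium 24 (not isolated), via organocerium 25 (not isolated)
Conditions: 6, tBuLi, Et2O, −78 °C; anhydrous CeCl3, THF, −78 °C; then 23, −78 °C
Reagents that add atoms: none
Why: Organocerium 1,2-addition (low basicity, so the enolisable ketone is not deprotonated and the lactone is spared); the C3 oxygen is an acyloxy oxygen that chelates poorly, so attack should follow the polar Felkin–Anh model (C3–O anti to the nucleophile, approach past C3–H) and give the (4S) carbinol.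

Step 16
Reactants: 26 tertiary alcohol
Product: 27 aldehyde
Conditions: (COCl)2, DMSO, CH2Cl2, −78 to −30 °C; iPr2NEt, −78 to 0 °C
Reagents that add atoms: none
Why: Swern conditions cleave and oxidise a primary triethylsilyl ether directly to the aldehyde, while the tertiary alcohol, the PMB ether and the bulky silyl ether are inert and the hindered base should not epimerise C7.

Step 17
Reactants: 27 aldehyde; 28 tert-butyl diazoacetate
Product: 29 β-keto ester
Conditions: SnCl2 (cat.), CH2Cl2, rt
Reagents that add atoms: none
Why: Roskamp reaction: the diazo ester adds to the Lewis-acid-activated aldehyde and a 1,2-hydride shift with loss of N2 gives the β-keto ester in one step, a reaction suited to α-alkoxy aldehydes without loss of configuration.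

Step 18
Reactants: 29 β-keto ester
Product: 30 seco alcohol
Conditions: Bu4NF, AcOH, THF, 0 °C to rt
Reagents that add atoms: none
Why: Buffered fluoride removes the primary allylic silyl ether, the β-keto ester, lactone and PMB ether being stable and the only other hydroxyl being tertiary.

Step 19
Reactants: 30 seco alcohol
Product: 32 macrolactone, via acylketene 31 (not isolated)
Conditions: toluene, reflux, high dilution (slow addition)
Reagents that add atoms: none
Why: Thermolysis of the tert-butyl β-keto ester expels tert-butanol to give an acylketene that the primary allylic C10 hydroxyl traps in a 16-membered macrolactonisation, whereas addition of the tertiary C4 hydroxyl would give a strained eight-membered tertiary ester that reverts to the acylketene.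

Step 20
Reactants: 32 macrolactone
Product: 33 macrocyclic ketone
Conditions: Pd(PPh3)4 (10 mol%), THF, 50 °C, high dilution
Reagents that add atoms: none
Why: Proposed new method: zerovalent palladium should ionise the allylic C10–O bond of 32 to a π-allyl complex spanning C10–C12 with a tethered β-keto carboxylate, which loses CO2 to an enolate fixed at C8–C9; C9 then bonds to the primary terminus C10 and releases the catalyst, so the 16-membered lactone contracts to the 14-membered carbocycle. The closest known reaction type is the palladium-catalysed decarboxylative allylation of acyclic and small-ring allyl β-keto esters (Tsuji–Trost chemistry with a Carroll-type outcome, geranyl esters included); its use to contract a macrolactone is the untested element. The 14-membered ring closes by intramolecular C-allylation in which nucleophile and electrophile are generated inside the same ring and stay tethered through C1–C8, so closure is an ion-pair recombination favoured over crossover by high dilution. No stereocentre is formed, and C7 is not at risk because decarboxylation places the enolate only on the C9 side of the ketone. The step needs attack at C10 and not at the tertiary C12, which the preference of palladium allyl complexes for the less substituted terminus should secure, and retention of the E geometry, which should hold because syn–anti isomerisation would require a σ-bond to the tertiary C12.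

Step 21
Reactants: 33 macrocyclic ketone
Product: 34 exomethylene compound
Conditions: Zn, CH2Br2, TiCl4, THF/CH2Cl2, 0 °C to rt
Reagents that add atoms: dibromomethane (BrCBr)
Why: Lombardo methylenation with the non-basic zinc–titanium methylene reagent converts the hindered α-alkoxy ketone into the 1,1-disubstituted alkene without enolisation, so C7 is not epimerised, and it tolerates the lactone and the free tertiary alcohol.

Step 22
Reactants: 34 exomethylene compound
Product: 35 C4 silyl ether
Conditions: Et3SiOTf, 2,6-lutidine, CH2Cl2, −78 to 0 °C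
Reagents that add atoms: triethylsilyl trifluoromethanesulfonate (CC[Si](CC)(CC)OS(=O)(=O)C(F)(F)F)
Why: Silyl triflate silylation of the tertiary C4 hydroxyl, done so that this oxygen cannot displace the C7 leaving group (tetrahydrofuran formation) in step 25.

Step 23
Reactants: 35 C4 silyl ether
Product: 36 epoxide
Conditions: L-fructose-derived Shi ketone (enantiomer of the usual D-fructose-derived catalyst), KHSO5 (as Oxone, 2KHSO5·KHSO4·K2SO4), K2CO3, Bu4NHSO4, MeCN/CH2(OMe)2, aq. Na2B4O7 buffer, 0 °C
Reagents that add atoms: potassium peroxymonosulfate ([K+].[O-]S(=O)(=O)OO)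
Why: Shi epoxidation: the chiral dioxirane should oxidise the electron-rich E-trisubstituted C11=C12 alkene faster than the 1,1-disubstituted allylic-ether alkene, and since the D-fructose-derived ketone gives R,R epoxides from such alkenes, its enantiomer should deliver the (11S,12S) epoxide.

Step 24
Reactants: 36 epoxide
Product: 37 allylic alcohol
Conditions: DDQ, CH2Cl2/pH 7 buffer, 0 °C
Reagents that add atoms: none
Why: Oxidative cleavage of the PMB ether frees the (7R)-allylic alcohol while the triethylsilyl ether, epoxide and lactone are untouched.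

Step 25
Reactants: 37 allylic alcohol
Product: 39 perketal, via mesylate 38 (not isolated)
Conditions: MsCl, Et3N, THF, −30 °C; then transferred into 2-methoxyprop-2-yl hydroperoxide, KOtBu, DMF, 0 °C
Reagents that add atoms: 2-methoxyprop-2-yl hydroperoxide (COC(C)(C)OO)
Why: Sulfonylation followed by SN2 displacement with the anion of a monoprotected hydrogen peroxide should give the peroxide with inversion (C7 becomes S); the non-hydroxide nucleophile spares the lactone and the silylated C4 oxygen cannot compete.

Step 26
Reactants: 39 perketal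
Product: 41 target hydroperoxide, via hydroxy perketal 40 (not isolated)
Conditions: HF·pyridine, pyridine, THF, 0 °C to rt; then AcOH/THF/H2O, rt
Reagents that add atoms: none
Why: Pyridine-buffered fluoride removes the tertiary triethylsilyl ether without opening the epoxide, and mild acid hydrolysis of the 2-methoxyprop-2-yl perketal then releases the hydroperoxide, no stereocentre being touched.

**Compound list**
1 | (R)-malic acid, (2R)-2-hydroxybutanedioic acid | OC(=O)C[C@@H](O)C(O)=O | starting material
2 | (2R)-butane-1,2,4-triol | OCC[C@@H](O)CO | intermediate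
3 | [(2R,4R)-2-(4-methoxyphenyl)-1,3-dioxan-4-yl]methanol (cis acetal) | OC[C@H]1CCO[C@H](O1)c1ccc(OC)cc1 | intermediate
4 | triethyl{[(2R,4R)-2-(4-methoxyphenyl)-1,3-dioxan-4-yl]methoxy}silane | CC[Si](CC)(CC)OC[C@H]1CCO[C@H](O1)c1ccc(OC)cc1 | intermediate
5 | (3R)-3-[(4-methoxybenzyl)oxy]-4-[(triethylsilyl)oxy]butan-1-ol (C5–C8 unit, carbinol carbon = C7) | OCC[C@@H](OCc1ccc(OC)cc1)CO[Si](CC)(CC)CC | intermediate
6 | {[(2R)-4-iodo-2-[(4-methoxybenzyl)oxy]butyl]oxy}triethylsilane | ICC[C@@H](OCc1ccc(OC)cc1)CO[Si](CC)(CC)CC | intermediate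
7 | (R)-(+)-limonene | CC1=CC[C@@H](CC1)C(C)=C | starting material
8 | 2-[(1R)-4-methylcyclohex-3-en-1-yl]propan-1-ol, both epimers at the side-chain CH (future C15) | CC1=CC[C@@H](CC1)C(C)CO | intermediate
9 | (4R)-4-(3-hydroperoxy-3-methoxybutyl)-5-methyloxan-2-ol, isomer mixture at the other centres | CC(OC)(OO)CC[C@@H]1CC(O)OCC1C | intermediate (not isolated)
10 | (4R)-4-(3-hydroperoxy-3-methoxybutyl)-2-methoxy-5-methyloxane, isomer mixture at the other centres | CC(OC)(OO)CC[C@@H]1CC(OC)OCC1C | intermediate (not isolated)
11 | 4-[(4R)-2-methoxy-5-methyloxan-4-yl]butan-2-one, anomers and C15 epimers | CC(=O)CC[C@@H]1CC(OC)OCC1C | intermediate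
12 | triethyl phosphonoacetate | CCOC(=O)CP(=O)(OCC)OCC | starting material
13 | ethyl (2E)-5-[(4R)-2-methoxy-5-methyloxan-4-yl]-3-methylpent-2-enoate | CCOC(=O)/C=C(\C)CC[C@@H]1CC(OC)OCC1C | intermediate
14 | (2E)-5-[(4R)-2-methoxy-5-methyloxan-4-yl]-3-methylpent-2-en-1-ol | OC/C=C(\C)CC[C@@H]1CC(OC)OCC1C | intermediate
15 | tert-butyl{[(2E)-5-[(4R)-2-methoxy-5-methyloxan-4-yl]-3-methylpent-2-en-1-yl]oxy}diphenylsilane | CC(C)(C)[Si](c1ccccc1)(c1ccccc1)OC/C=C(\C)CC[C@@H]1CC(OC)OCC1C | intermediate
16 | (4R)-4-[(3E)-5-[(tert-butyldiphenylsilyl)oxy]-3-methylpent-3-en-1-yl]-5-methyloxan-2-ol (lactol; C3 masked aldehyde) | CC(C)(C)[Si](c1ccccc1)(c1ccccc1)OC/C=C(\C)CC[C@@H]1CC(O)OCC1C | intermediate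
17 | ethyl vinyl ether | C=COCC | starting material
18 | 1-ethoxyvinyllithium | [Li]C(=C)OCC | intermediate (not isolated)
19 | (5R,8E)-10-[(tert-butyldiphenylsilyl)oxy]-2-ethoxy-5-(1-hydroxypropan-2-yl)-8-methyldeca-1,8-dien-3-ol, epimers at C3 and C15 | CC(C)(C)[Si](c1ccccc1)(c1ccccc1)OC/C=C(\C)CC[C@@H](C(C)CO)CC(O)C(=C)OCC | intermediate (not isolated)
20 | (5R,8E)-10-[(tert-butyldiphenylsilyl)oxy]-3-hydroxy-5-(1-hydroxypropan-2-yl)-8-methyldec-8-en-2-one, epimers at C3 and C15 | CC(C)(C)[Si](c1ccccc1)(c1ccccc1)OC/C=C(\C)CC[C@@H](C(C)CO)CC(O)C(C)=O | intermediate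
21 | (4R)-6-acetyl-4-[(3E)-5-[(tert-butyldiphenylsilyl)oxy]-3-methylpent-3-en-1-yl]-3-methyloxan-2-ol, isomer mixture | CC(C)(C)[Si](c1ccccc1)(c1ccccc1)OC/C=C(\C)CC[C@@H]1CC(OC(O)C1C)C(C)=O | intermediate (not isolated)
22 | (4R)-6-acetyl-4-[(3E)-5-[(tert-butyldiphenylsilyl)oxy]-3-methylpent-3-en-1-yl]-3-methyloxan-2-one, epimers at C3 and C15 | CC(C)(C)[Si](c1ccccc1)(c1ccccc1)OC/C=C(\C)CC[C@@H]1CC(OC(=O)C1C)C(C)=O | intermediate
23 | (3S,4R,6R)-6-acetyl-4-[(3E)-5-[(tert-butyldiphenylsilyl)oxy]-3-methylpent-3-en-1-yl]-3-methyloxan-2-one (cembrane 1R,3R,15S; all-equatorial) | CC(C)(C)[Si](c1ccccc1)(c1ccccc1)OC/C=C(\C)CC[C@@H]2C[C@@H](OC(=O)[C@H]2C)C(C)=O | intermediate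
24 | (3R)-3-[(4-methoxybenzyl)oxy]-4-[(triethylsilyl)oxy]butyllithium | [Li]CC[C@@H](OCc1ccc(OC)cc1)CO[Si](CC)(CC)CC | intermediate (not isolated)
25 | dichloro{(3R)-3-[(4-methoxybenzyl)oxy]-4-[(triethylsilyl)oxy]butyl}cerium | Cl[Ce](Cl)CC[C@@H](OCc1ccc(OC)cc1)CO[Si](CC)(CC)CC | intermediate (not isolated)
26 | seco tertiary alcohol (1R,3R,4S,7R,15S,11E): lactone 23 with C4 now C(OH)(CH3) carrying C5H2–C6H2–C7H(OPMB)–C8H2OSiEt3 | CC(C)(C)[Si](c1ccccc1)(c1ccccc1)OC/C=C(\C)CC[C@@H]2C[C@@H](OC(=O)[C@H]2C)[C@@](C)(O)CC[C@@H](OCc1ccc(OC)cc1)CO[Si](CC)(CC)CC | intermediate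
27 | C8 aldehyde (1R,3R,4S,7R,15S,11E): as 26 with C8 = CHO | CC(C)(C)[Si](c1ccccc1)(c1ccccc1)OC/C=C(\C)CC[C@@H]2C[C@@H](OC(=O)[C@H]2C)[C@@](C)(O)CC[C@@H](OCc1ccc(OC)cc1)C=O | intermediate
28 | tert-butyl diazoacetate | CC(C)(C)OC(=O)C=[N+]=[N-] | starting material
29 | tert-butyl β-keto ester (1R,3R,4S,7R,15S,11E): C8 ketone, C9H2, CO2tBu; C10–OSi(tBu)Ph2 | CC(C)(C)[Si](c1ccccc1)(c1ccccc1)OC/C=C(\C)CC[C@@H]2C[C@@H](OC(=O)[C@H]2C)[C@@](C)(O)CC[C@@H](OCc1ccc(OC)cc1)C(=O)CC(=O)OC(C)(C)C | intermediate
30 | seco alcohol (1R,3R,4S,7R,15S,11E): as 29 with free C10–OH | OC/C=C(\C)CC[C@@H]2C[C@@H](OC(=O)[C@H]2C)[C@@](C)(O)CC[C@@H](OCc1ccc(OC)cc1)C(=O)CC(=O)OC(C)(C)C | intermediate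
31 | acylketene (1R,3R,4S,7R,15S,11E): C8 ketone with C9H=C=O | OC/C=C(\C)CC[C@@H]2C[C@@H](OC(=O)[C@H]2C)[C@@](C)(O)CC[C@@H](OCc1ccc(OC)cc1)C(=O)C=C=O | intermediate (not isolated)
32 | 16-membered allyl β-keto macrolactone (1R,3R,4S,7R,15S,11E): ring C8(=O)–C9H2–C(=O)–O–C10H2–C11H=C12(CH3)–C13–C14–C1–C2–C3–C4–C5–C6–C7; C7–OPMB, free C4–OH, δ-lactone C16–O–C3 | O=C1CC(=O)OC/C=C(\C)CC[C@@H]2C[C@@H](OC(=O)[C@H]2C)[C@@](C)(O)CC[C@H]1OCc1ccc(OC)cc1 | intermediate (key-step precursor)
33 | 14-membered C8 ketone (1R,3R,4S,7R,15S,11E): C9–C10 bond formed; C7–OPMB, free C4–OH | O=C1CC/C=C(\C)CC[C@@H]2C[C@@H](OC(=O)[C@H]2C)[C@@](C)(O)CC[C@H]1OCc1ccc(OC)cc1 | intermediate (key-step product)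
34 | exomethylene compound (1R,3R,4S,7R,15S,11E): C8=C19H2 | C=C1CC/C=C(\C)CC[C@@H]2C[C@@H](OC(=O)[C@H]2C)[C@@](C)(O)CC[C@H]1OCc1ccc(OC)cc1 | intermediate
35 | C4 triethylsilyl ether of 34 (1R,3R,4S,7R,15S,11E) | C=C1CC/C=C(\C)CC[C@@H]2C[C@@H](OC(=O)[C@H]2C)[C@@](C)(O[Si](CC)(CC)CC)CC[C@H]1OCc1ccc(OC)cc1 | intermediate
36 | 11,12-epoxide (1R,3R,4S,7R,11S,12S,15S): C7–OPMB, C4–OSiEt3 | C=C1CC[C@@H]2O[C@@]2(C)CC[C@@H]2C[C@@H](OC(=O)[C@H]2C)[C@@](C)(O[Si](CC)(CC)CC)CC[C@H]1OCc1ccc(OC)cc1 | intermediate
37 | (7R)-allylic alcohol (1R,3R,4S,7R,11S,12S,15S): C4–OSiEt3 | C=C1CC[C@@H]2O[C@@]2(C)CC[C@@H]2C[C@@H](OC(=O)[C@H]2C)[C@@](C)(O[Si](CC)(CC)CC)CC[C@H]1O | intermediate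
38 | (7R)-methanesulfonate of 37 | C=C1CC[C@@H]2O[C@@]2(C)CC[C@@H]2C[C@@H](OC(=O)[C@H]2C)[C@@](C)(O[Si](CC)(CC)CC)CC[C@H]1OS(C)(=O)=O | intermediate (not isolated)
39 | (7S)-2-methoxypropan-2-yl peroxide (1R,3R,4S,7S,11S,12S,15S): C4–OSiEt3 | C=C1CC[C@@H]2O[C@@]2(C)CC[C@@H]2C[C@@H](OC(=O)[C@H]2C)[C@@](C)(O[Si](CC)(CC)CC)CC[C@@H]1OOC(C)(C)OC | intermediate
40 | (7S)-2-methoxypropan-2-yl peroxide with free C4–OH (1R,3R,4S,7S,11S,12S,15S) | C=C1CC[C@@H]2O[C@@]2(C)CC[C@@H]2C[C@@H](OC(=O)[C@H]2C)[C@@](C)(O)CC[C@@H]1OOC(C)(C)OC | intermediate (not isolated)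
41 | CNP0319766.2, (1R,3R,4S,7S,11S,12S,15S)-7-hydroperoxy-4-hydroxy-11,12-epoxycembr-8(19)-en-16,3-olide | C=C1CC[C@@H]2O[C@@]2(C)CC[C@@H]2C[C@@H](OC(=O)[C@H]2C)[C@@](C)(O)CC[C@@H]1OO | target

**Step count**
Total: 26 steps. Longest linear sequence: 21 steps (steps 6–26 from (R)-limonene); the C5–C8 iodide 6 takes 5 steps (steps 1–5).

**Steps most likely to fail**

Risk 1, step 20 (Proposed new method). The enolate and the π-allyl unit may recombine between molecules (oligomers), the enolate may be protonated while the allyl unit eliminates to a diene, attack may occur at the tertiary terminus, or the alkene geometry may scramble. Fallback with known chemistry, setting out from 30 and returning at 33: the primary allylic hydroxyl of 30 is converted with ClCO2Me and pyridine into the allylic methyl carbonate F1. Pd(PPh3)4 in THF under high dilution then effects a Tsuji–Trost macrocyclisation, in which the methoxide released on ionisation deprotonates the β-keto ester and the stabilised carbanion attacks the primary allyl terminus, to give the 14-membered tert-butyl β-keto ester F2 (C9 epimers). Heating F2 in wet DMSO at about 130 °C removes the ester group (loss of isobutene, then decarboxylation of the β-keto acid) and gives ketone 33.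

Risk 2, step 25. The peroxide anion may attack the exomethylene terminus (SN2′), the mesylate may eliminate to a diene or ionise with loss of configuration, or the nucleophile may add to the lactone. Fallback, setting out from 37 and returning at 41: 37 is treated with PPh3, diethyl azodicarboxylate and 2-nitrobenzenesulfonylhydrazide (Mitsunobu conditions). The resulting allylic diazene loses N2 in a sigmatropic shift that moves the double bond to C7=C8 and turns C19 into a methyl group, giving the trisubstituted alkene F3. A Schenck ene reaction of F3 (O2, light, tetraphenylporphyrin, CH2Cl2, 0 °C) abstracts a C19 hydrogen and places the hydroperoxide on C7 while restoring the exomethylene, giving the silyl-protected hydroperoxide F4. The epoxide and lactone are inert to singlet oxygen; facial and regiochemical isomers would have to be separated. HF·pyridine then gives 41.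

Risk 3, step 15. The facial selectivity at the C4 ketone may be poor or opposite to the Felkin–Anh prediction, and enolisation or addition to the lactone may compete. Fallback, setting out from 16 and 6 and returning at 26; it exchanges the order in which the two carbon groups reach C4, so that a bias towards the wrong epimer becomes the right one. Iodide 6 alkylates 2-lithio-1,3-dithiane to give the dithiane F5. Lithiated F5 (tBuLi, THF/HMPA) adds to lactol 16 to give the dithiane adduct F6, and I2 with NaHCO3 in aqueous acetone unmasks the keto diol F7. Oxidative lactonisation (TEMPO, PhI(OAc)2) and DBU equilibration as in steps 13 and 14 give the acyl lactone F8, whose C4 ketone carries the C5–C8 chain. Addition of MeLi/CeCl3 from the face that the chain nucleophile used in step 15 then gives 26.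

**Further compounds**
F1 | step 20 | allylic methyl carbonate of seco alcohol 30 (1R,3R,4S,7R,15S,11E) | COC(=O)OC/C=C(\C)CC[C@@H]2C[C@@H](OC(=O)[C@H]2C)[C@@](C)(O)CC[C@@H](OCc1ccc(OC)cc1)C(=O)CC(=O)OC(C)(C)C
F2 | step 20 | 14-membered tert-butyl β-keto ester, ketone 33 carrying CO2tBu at C9 (C9 epimers) | O=C1C(C(=O)OC(C)(C)C)C/C=C(\C)CC[C@@H]2C[C@@H](OC(=O)[C@H]2C)[C@@](C)(O)CC[C@H]1OCc1ccc(OC)cc1
F3 | step 25 | (7E)-7,8-alkene with C19 methyl, no oxygen at C7 (1R,3R,4S,11S,12S,15S), C4–OSiEt3 | C1C/C=C(\C)CC[C@@H]2O[C@@]2(C)CC[C@@H]2C[C@@H](OC(=O)[C@H]2C)[C@@]1(C)O[Si](CC)(CC)CC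
F4 | step 25 | C4 triethylsilyl ether of the target hydroperoxide (1R,3R,4S,7S,11S,12S,15S) | C=C1CC[C@@H]2O[C@@]2(C)CC[C@@H]2C[C@@H](OC(=O)[C@H]2C)[C@@](C)(O[Si](CC)(CC)CC)CC[C@@H]1OO
F5 | step 15 | 2-{(3R)-3-[(4-methoxybenzyl)oxy]-4-[(triethylsilyl)oxy]butyl}-1,3-dithiane | C1CSC(SC1)CC[C@@H](OCc1ccc(OC)cc1)CO[Si](CC)(CC)CC
F6 | step 15 | dithiane adduct: diol from 16 with C4 as the 1,3-dithiane carbon bearing the C5–C8 chain (C3 and C15 epimers) | CC(C)(C)[Si](c1ccccc1)(c1ccccc1)OC/C=C(\C)CC[C@@H](C(C)CO)CC(O)C1(SCCCS1)CC[C@@H](OCc1ccc(OC)cc1)CO[Si](CC)(CC)CC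
F7 | step 15 | keto diol with the C4 ketone bearing the C5–C8 chain (C3 and C15 epimers) | CC(C)(C)[Si](c1ccccc1)(c1ccccc1)OC/C=C(\C)CC[C@@H](C(C)CO)CC(O)C(=O)CC[C@@H](OCc1ccc(OC)cc1)CO[Si](CC)(CC)CC
F8 | step 15 | acyl lactone (1R,3R,7R,15S,11E): analogue of 23 with the C5–C8 chain in place of the acetyl methyl group | CC(C)(C)[Si](c1ccccc1)(c1ccccc1)OC/C=C(\C)CC[C@@H]2C[C@@H](OC(=O)[C@H]2C)C(=O)CC[C@@H](OCc1ccc(OC)cc1)CO[Si](CC)(CC)CC
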